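**Assumption:** atoms carry germacrane numbers (C1–C15; target = 4S,8S,10S,5E); the Cu(II)/(S,S)-t-Bu-box catalyst is taken to attack butane-2,3-dione with the same facial sense as pyruvate esters; the enol geometry of 5 and 7 is immaterial.

## Retrosynthetic overview

1. Target 30 ⇐ bis-silyl ether 29 ⇐ singlet-oxygen oxidation/dehydration of the fused furan in 25. The ylidene butenolide is unveiled last, so its C5=C6 geometry is fixed by the ring.
2. 25 ⇐ alcohol 20 ⇐ lactone 18 by the key step: lactone-opening intramolecular Claisen (C1–C2) plus cyclodehydration, which closes the ten-membered carbocycle and the 3(2H)-furanone together and frees 8-OH.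
3. 18 ⇐ γ-keto ester 16 (transfer hydrogenation sets C8; C10 comes from bromide 14) ⇐ thioester 13 by Pd-catalysed acylation (C8–C9).
4. 13 ⇐ Feist–Benary annulation of β-keto thioester 8 with chloroketone 11; 8 ⇐ Cu-catalysed vinylogous aldol of butane-2,3-dione (sets C4).
5. Ring order: furan (butenolide surrogate) → γ-lactone (temporary) → carbocycle + furanone (one operation) → butenolide.

## Route

**Step 1**
Reactants: 1 2,2,6-trimethyl-4H-1,3-dioxin-4-one; 2 ethanethiol
Product: 4 S-ethyl 3-oxobutanethioate, via acetylketene 3 (not isolated)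
Conditions: PhMe, 110 °C, sealed tube
Reagents that add atoms: none
Why: Thermal retro-[4+2] of the dioxinone releases acetylketene, which the thiol traps (acylketene trapping) to give the β-keto thioester.

**Step 2**
Reactants: 4 S-ethyl 3-oxobutanethioate
Product: 5 1-(ethylsulfanyl)-1,3-bis[(trimethylsilyl)oxy]buta-1,3-diene
Conditions: TMSOTf (2.2 equiv), Et3N, Et2O, 0 °C
Reagents that add atoms: trimethylsilyl trifluoromethanesulfonate, C[Si](C)(C)OS(=O)(=O)C(F)(F)F
Why: Double soft enolisation/O-silylation gives the Chan-type 1,3-bis(silyloxy)diene, a γ-nucleophilic acetoacetate equivalent.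

**Step 3**
Reactants: 6 butane-2,3-dione; 5 1-(ethylsulfanyl)-1,3-bis[(trimethylsilyl)oxy]buta-1,3-diene
Product: 8 S-ethyl (5S)-5-methyl-3,6-dioxo-5-[(trimethylsilyl)oxy]heptanethioate, via enol silane adduct 7 (not isolated)
Conditions: [Cu((S,S)-t-Bu-box)](OTf)2 (10 mol %), THF, −78 °C; then 0.1 M HCl/THF, 0 °C, 5 min
Reagents that add atoms: none
Why: Cu(II)–bis(oxazoline)-catalysed vinylogous Mukaiyama aldol; the diene terminus adds to one face of the chelated 1,2-diketone and sets C4 (S), silyl transfer caps the tertiary oxygen, and brief acid cleaves only the enol silane.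

**Step 4**
Reactants: 9 3-chloropropane-1,2-diol (racemic)
Product: 10 1-[(tert-butyldimethylsilyl)oxy]-3-chloropropan-2-ol
Conditions: TBSCl, imidazole, CH2Cl2, 0 °C
Reagents that add atoms: tert-butyldimethylsilyl chloride, CC(C)(C)[Si](C)(C)Cl
Why: Selective silylation of the primary hydroxyl of a 1,2-diol.

**Step 5**
Reactants: 10 1-[(tert-butyldimethylsilyl)oxy]-3-chloropropan-2-ol
Product: 11 1-[(tert-butyldimethylsilyl)oxy]-3-chloropropan-2-one
Conditions: Dess–Martin periodinane, CH2Cl2, 25 °C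
Reagents that add atoms: none
Why: Dess–Martin oxidation of the secondary alcohol; the stereocentre of 10 disappears.

**Step 6**
Reactants: 8 S-ethyl (5S)-5-methyl-3,6-dioxo-5-[(trimethylsilyl)oxy]heptanethioate; 11 1-[(tert-butyldimethylsilyl)oxy]-3-chloropropan-2-one
Product: 13 S-ethyl 4-{[(tert-butyldimethylsilyl)oxy]methyl}-2-{(2S)-2-methyl-3-oxo-2-[(trimethylsilyl)oxy]butyl}furan-3-carbothioate, via hydroxydihydrofuran 12 (not isolated)
Conditions: pyridine, 4 Å MS, 60 °C
Reagents that add atoms: none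
Why: Feist–Benary furan synthesis (aldol of the β-keto thioester onto the chloroketone carbonyl, enol O-alkylation, dehydration) places C5/C8/C13/H on the four furan carbons; C4 is untouched and its silyl ether stops lactonisation onto the thioester.

**Step 7**
Reactants: 13 S-ethyl 4-{[(tert-butyldimethylsilyl)oxy]methyl}-2-{(2S)-2-methyl-3-oxo-2-[(trimethylsilyl)oxy]butyl}furan-3-carbothioate; 14 methyl (2R)-3-bromo-2-methylpropanoate
Product: 16 methyl (2S)-4-[4-{[(tert-butyldimethylsilyl)oxy]methyl}-2-{(2S)-2-methyl-3-oxo-2-[(trimethylsilyl)oxy]butyl}furan-3-yl]-2-methyl-4-oxobutanoate, via alkylzinc bromide 15 (not isolated)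
Conditions: Zn, LiCl, THF, 40 °C; then 13, PdCl2(PPh3)2 (5 mol %), PhMe, 25 °C
Reagents that add atoms: none
Why: Fukuyama coupling (Pd-catalysed acylation of an alkylzinc by a thioester) forms C8–C9 without touching the methyl ketone; the C10 centre from 14 is not involved (R→S is only a CIP priority change).

**Step 8**
Reactants: 16 methyl (2S)-4-[4-{[(tert-butyldimethylsilyl)oxy]methyl}-2-{(2S)-2-methyl-3-oxo-2-[(trimethylsilyl)oxy]butyl}furan-3-yl]-2-methyl-4-oxobutanoate
Product: 18 (3S,5S)-5-[4-{[(tert-butyldimethylsilyl)oxy]methyl}-2-{(2S)-2-methyl-3-oxo-2-[(trimethylsilyl)oxy]butyl}furan-3-yl]-3-methyloxolan-2-one, via hydroxy ester 17 (not isolated)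
Conditions: RuCl[(S,S)-TsDPEN](p-cymene) (3 mol %), t-BuOK (6 mol %), i-PrOH, 25 °C
Reagents that add atoms: none
Why: Noyori asymmetric transfer hydrogenation reduces the heteroaryl ketone under catalyst control to the (S)-carbinol (C8) while the hindered α-silyloxy methyl ketone is left alone; the alkoxide lactonises to the cis-lactone, which also makes the reduction irreversible.

**Step 9 (key step)**
Reactants: 18 (3S,5S)-5-[4-{[(tert-butyldimethylsilyl)oxy]methyl}-2-{(2S)-2-methyl-3-oxo-2-[(trimethylsilyl)oxy]butyl}furan-3-yl]-3-methyloxolan-2-one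
Product: 20 (4S,8S,10S)-tricyclic furanone alcohol (1,4-epoxy-8-hydroxy-3-oxogermacr-1-ene with a furan fused at C6–C7 and 13-OTBS), via macrocyclic diketone 19 (not isolated)
Conditions: LiHMDS (1.1 equiv), THF (2 mM, slow addition), −78 → 25 °C; AcOH; then TsOH·H2O (cat.), CH2Cl2, 25 °C
Reagents that add atoms: none
Why: Proposed new method: the methyl-ketone lithium enolate (the only enolisable ketone site) attacks the γ-lactone carbonyl, the tetrahedral intermediate expels the C8 alkoxide to open the lactone and close the ten-membered ring (helped by the cis-disposed ortho substituents on the furan and by irreversible diketonate formation), and acid then removes the TMS group and cyclodehydrates the α′-hydroxy-1,3-diketone to the 3(2H)-furanone, so two rings form with no new stereocentre; closest known chemistry is the crossed Claisen/Dieckmann acylation of ketone enolates by lactones followed by acid cyclodehydration of α′-hydroxy-1,3-diketones to 3(2H)-furanones.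

**Step 10**
Reactants: 21 ethyl 2-(hydroxymethyl)prop-2-enoate
Product: 22 ethyl 2-{[(tert-butyldimethylsilyl)oxy]methyl}prop-2-enoate
Conditions: TBSCl, imidazole, DMF, 25 °C
Reagents that add atoms: tert-butyldimethylsilyl chloride, CC(C)(C)[Si](C)(C)Cl
Why: Standard silylation of a primary allylic alcohol.

**Step 11**
Reactants: 22 ethyl 2-{[(tert-butyldimethylsilyl)oxy]methyl}prop-2-enoate
Product: 23 2-{[(tert-butyldimethylsilyl)oxy]methyl}prop-2-enoic acid
Conditions: LiOH, THF/H2O, 0 °C; then 1 M HCl to pH 4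
Reagents that add atoms: lithium hydroxide, [Li+].[OH-]
Why: Saponification of the ethyl ester; the primary TBS ether survives cold LiOH.

**Step 12**
Reactants: 20 (4S,8S,10S)-tricyclic furanone alcohol; 23 2-{[(tert-butyldimethylsilyl)oxy]methyl}prop-2-enoic acid
Product: 25 8-O-{2-[(tert-butyldimethylsilyloxy)methyl]acryloyl} ester of 20, via O-acylisourea 24 (not isolated)
Conditions: DCC, DMAP (cat.), CH2Cl2, 0 → 25 °C
Reagents that add atoms: none
Why: Steglich esterification acylates the only free hydroxyl (8-OH) with retention at C8.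

**Step 13**
Reactants: 25 8-O-{2-[(tert-butyldimethylsilyloxy)methyl]acryloyl} ester of 20
Product: 29 bis-TBS ether of the target, via furan endoperoxide 26 (not isolated), via hydroxybutenolide 27 (not isolated), via hemiketal trifluoroacetate 28 (not isolated)
Conditions: O2, hν, TPP (cat.), i-Pr2NEt, CH2Cl2, −78 °C; then (CF3CO)2O, −78 → 0 °C
Reagents that add atoms: oxygen, O=O
Why: Singlet-oxygen [4+2] on the electron-rich furan, then base-induced Kornblum–DeLaMare fragmentation (only C12 carries H, so C12 becomes the lactone carbonyl and C6 the hemiketal), then acylation/elimination of the hemiketal OH; the new C5=C6 bond can only be ring-cis, which is the required 5E geometry.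

**Step 14**
Reactants: 29 bis-TBS ether of the target
Product: 30 target (CNP0261115.1)
Conditions: HF·pyridine, THF, 0 °C
Reagents that add atoms: none
Why: Fluoride-mediated cleavage of both primary TBS ethers under non-basic conditions that spare the acrylate, the ylidene butenolide and the furanone.

## Compound list

1 | 2,2,6-trimethyl-4H-1,3-dioxin-4-one | CC1=CC(=O)OC(C)(C)O1 | starting material
2 | ethanethiol | CCS | starting material
3 | acetylketene | CC(=O)C=C=O | intermediate (not isolated)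
4 | S-ethyl 3-oxobutanethioate | CCSC(=O)CC(C)=O | intermediate
5 | 1-(ethylsulfanyl)-1,3-bis[(trimethylsilyl)oxy]buta-1,3-diene | C=C(O[Si](C)(C)C)C=C(O[Si](C)(C)C)SCC | intermediate
6 | butane-2,3-dione | CC(=O)C(C)=O | starting material
7 | S-ethyl (5S)-5-methyl-6-oxo-3,5-bis[(trimethylsilyl)oxy]hept-2-enethioate | CCSC(=O)C=C(O[Si](C)(C)C)C[C@](C)(O[Si](C)(C)C)C(C)=O | intermediate (not isolated)
8 | S-ethyl (5S)-5-methyl-3,6-dioxo-5-[(trimethylsilyl)oxy]heptanethioate | CCSC(=O)CC(=O)C[C@](C)(O[Si](C)(C)C)C(C)=O | intermediate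
9 | 3-chloropropane-1,2-diol (racemic) | OCC(O)CCl | starting material
10 | 1-[(tert-butyldimethylsilyl)oxy]-3-chloropropan-2-ol (racemic) | CC(C)(C)[Si](C)(C)OCC(O)CCl | intermediate
11 | 1-[(tert-butyldimethylsilyl)oxy]-3-chloropropan-2-one | CC(C)(C)[Si](C)(C)OCC(=O)CCl | intermediate
12 | S-ethyl 4-{[(tert-butyldimethylsilyl)oxy]methyl}-4-hydroxy-2-{(2S)-2-methyl-3-oxo-2-[(trimethylsilyl)oxy]butyl}-4,5-dihydrofuran-3-carbothioate (epimers at C4 of the ring) | CCSC(=O)C1=C(C[C@](C)(O[Si](C)(C)C)C(C)=O)OCC1(O)CO[Si](C)(C)C(C)(C)C | intermediate (not isolated)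
13 | S-ethyl 4-{[(tert-butyldimethylsilyl)oxy]methyl}-2-{(2S)-2-methyl-3-oxo-2-[(trimethylsilyl)oxy]butyl}furan-3-carbothioate | CCSC(=O)c1c(CO[Si](C)(C)C(C)(C)C)coc1C[C@](C)(O[Si](C)(C)C)C(C)=O | intermediate
14 | methyl (2R)-3-bromo-2-methylpropanoate | COC(=O)[C@@H](C)CBr | starting material
15 | [(2R)-3-methoxy-2-methyl-3-oxopropyl]zinc bromide | COC(=O)[C@@H](C)C[Zn]Br | intermediate (not isolated)
16 | methyl (2S)-4-[4-{[(tert-butyldimethylsilyl)oxy]methyl}-2-{(2S)-2-methyl-3-oxo-2-[(trimethylsilyl)oxy]butyl}furan-3-yl]-2-methyl-4-oxobutanoate | COC(=O)[C@@H](C)CC(=O)c1c(CO[Si](C)(C)C(C)(C)C)coc1C[C@](C)(O[Si](C)(C)C)C(C)=O | intermediate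
17 | methyl (2S,4S)-4-[4-{[(tert-butyldimethylsilyl)oxy]methyl}-2-{(2S)-2-methyl-3-oxo-2-[(trimethylsilyl)oxy]butyl}furan-3-yl]-4-hydroxy-2-methylbutanoate | COC(=O)[C@@H](C)C[C@H](O)c1c(CO[Si](C)(C)C(C)(C)C)coc1C[C@](C)(O[Si](C)(C)C)C(C)=O | intermediate (not isolated)
18 | (3S,5S)-5-[4-{[(tert-butyldimethylsilyl)oxy]methyl}-2-{(2S)-2-methyl-3-oxo-2-[(trimethylsilyl)oxy]butyl}furan-3-yl]-3-methyloxolan-2-one (cis-lactone) | C[C@H]1C[C@H](OC1=O)c1c(CO[Si](C)(C)C(C)(C)C)coc1C[C@](C)(O[Si](C)(C)C)C(C)=O | intermediate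
19 | (4S,8S,10S)-macrocyclic 1,3-diketone: ten-membered carbocycle with C1 and C3 ketones, 4-Me, 4-OTMS, 8-OH, 10-Me, furan fused at C6–C7 (furan O on C6), CH2OTBS on the furan carbon next to C7 | O[C@H]1C[C@H](C)C(=O)CC(=O)[C@@](C)(O[Si](C)(C)C)Cc2occ(CO[Si](C)(C)C(C)(C)C)c21 | intermediate (not isolated)
20 | (4S,8S,10S)-tricyclic furanone alcohol: as 19 but with O bridging C1 and C4 as a 3(2H)-furanone (C1=C2, C3=O), free 8-OH | O[C@H]1C[C@H](C)C2=CC(=O)[C@](C)(Cc3occ(CO[Si](C)(C)C(C)(C)C)c31)O2 | intermediate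
21 | ethyl 2-(hydroxymethyl)prop-2-enoate | C=C(CO)C(=O)OCC | starting material
22 | ethyl 2-{[(tert-butyldimethylsilyl)oxy]methyl}prop-2-enoate | C=C(CO[Si](C)(C)C(C)(C)C)C(=O)OCC | intermediate
23 | 2-{[(tert-butyldimethylsilyl)oxy]methyl}prop-2-enoic acid | C=C(CO[Si](C)(C)C(C)(C)C)C(=O)O | intermediate
24 | O-acylisourea of 23 with DCC | C=C(CO[Si](C)(C)C(C)(C)C)C(=O)OC(=NC1CCCCC1)NC1CCCCC1 | intermediate (not isolated)
25 | 8-O-{2-[(tert-butyldimethylsilyloxy)methyl]acryloyl} ester of 20 | C=C(CO[Si](C)(C)C(C)(C)C)C(=O)O[C@H]1C[C@H](C)C2=CC(=O)[C@](C)(Cc3occ(CO[Si](C)(C)C(C)(C)C)c31)O2 | intermediate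
26 | 2,5-endoperoxide of the furan of 25 (O–O bridge C6 to C12) | C=C(CO[Si](C)(C)C(C)(C)C)C(=O)O[C@H]1C[C@H](C)C2=CC(=O)[C@](C)(CC34OOC(O3)C(CO[Si](C)(C)C(C)(C)C)=C41)O2 | intermediate (not isolated)
27 | 6-hydroxy-12,6-olide (γ-hydroxybutenolide, C7=C11, epimers at C6) | C=C(CO[Si](C)(C)C(C)(C)C)C(=O)O[C@H]1C[C@H](C)C2=CC(=O)[C@](C)(CC3(O)OC(=O)C(CO[Si](C)(C)C(C)(C)C)=C31)O2 | intermediate (not isolated)
28 | 6-O-trifluoroacetate of 27 | C=C(CO[Si](C)(C)C(C)(C)C)C(=O)O[C@H]1C[C@H](C)C2=CC(=O)[C@](C)(CC3(OC(=O)C(F)(F)F)OC(=O)C(CO[Si](C)(C)C(C)(C)C)=C31)O2 | intermediate (not isolated)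
29 | bis-TBS ether of the target (13-OTBS and side-chain OTBS; 5E) | C=C(CO[Si](C)(C)C(C)(C)C)C(=O)O[C@H]1C[C@H](C)C2=CC(=O)[C@](C)(/C=C3/OC(=O)C(CO[Si](C)(C)C(C)(C)C)=C31)O2 | intermediate
30 | CNP0261115.1, (4S,8S,10S,5E) | C=C(CO)C(=O)O[C@H]1C[C@H](C)C2=CC(=O)[C@](C)(/C=C3/OC(=O)C(CO)=C31)O2 | target

## Step count and risks

Total steps: 14. Longest linear sequence: 10 (steps 1, 2, 3, 6, 7, 8, 9, 12, 13, 14).

**Most likely to fail**

1. Step 9 (ten-membered ring by Claisen; oligomerisation, or 8-OH instead of 4-OH capturing the diketone). Fallback: close the ring at C8–C9 with palladium instead, starting from 13 and returning at 20. The lithium enolate of 13 (LiHMDS, THF, −78 °C) is acylated with ester 14 to give bromo diketone F1. TsOH cyclodehydrates this to furanone bromide F2, so the furanone exists before any ring closure. Zinc insertion gives alkylzinc F3, and an intramolecular Fukuyama acylation of the thioester (PdCl2(PPh3)2, high dilution) closes the carbocycle as 3-furyl ketone F4. Ru/(S,S)-TsDPEN transfer hydrogenation of F4 then gives 20.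

2. Step 8 (facial and chemoselectivity of the transfer hydrogenation on a doubly ortho-substituted 3-acylfuran). Fallback: build the lactone by allylation instead, starting from 13 and returning at 18; this also bypasses step 7. Fukuyama reduction (Et3SiH, Pd/C) gives aldehyde F5. Catalytic enantioselective chromium-mediated 2-(alkoxycarbonyl)allylation with ethyl 2-(bromomethyl)acrylate gives (S)-homoallylic alcohol F6, which lactonises to α-methylene lactone F7. Hydrogenation with RhCl(PPh3)3 adds H2 anti to the furyl group and gives cis-lactone 18.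

3. Step 3 (enantioselectivity and γ-regioselectivity with a thioester-derived bis-silyl diene, a combination without direct precedent). Fallback: use a dioxinone dienolate instead, starting from 1 and 6 and returning at 8. LDA/TMSCl converts 1 into dienol silane F8. The same Cu(II)/t-Bu-box aldol with 6 gives dioxinone adduct F9. Thermolysis of F9 with 2 (PhMe, 110 °C, sealed) generates acylketene F10, which the thiol traps to give 8.

## Further compounds

F1 | step 9 | S-ethyl 2-{(2S,7R)-8-bromo-2,7-dimethyl-3,5,6-trioxo... open-chain bromo 1,3-diketone: 13 acylated at the ketone methyl by the (2R)-3-bromo-2-methylpropanoyl group | CCSC(=O)c1c(CO[Si](C)(C)C(C)(C)C)coc1C[C@](C)(O[Si](C)(C)C)C(=O)CC(=O)[C@@H](C)CBr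
F2 | step 9 | S-ethyl 2-({(2S)-5-[(2R)-1-bromopropan-2-yl]-2-methyl-3-oxo-2,3-dihydrofuran-2-yl}methyl)-4-{[(tert-butyldimethylsilyl)oxy]methyl}furan-3-carbothioate | CCSC(=O)c1c(CO[Si](C)(C)C(C)(C)C)coc1C[C@]1(C)OC(=CC1=O)[C@@H](C)CBr
F3 | step 9 | alkylzinc bromide from F2 | CCSC(=O)c1c(CO[Si](C)(C)C(C)(C)C)coc1C[C@]1(C)OC(=CC1=O)[C@@H](C)C[Zn]Br
F4 | step 9 | (4S,10S)-8-oxo analogue of 20 (macrocyclic 3-furyl ketone) | O=C1C[C@H](C)C2=CC(=O)[C@](C)(Cc3occ(CO[Si](C)(C)C(C)(C)C)c31)O2
F5 | step 8 | 4-{[(tert-butyldimethylsilyl)oxy]methyl}-2-{(2S)-2-methyl-3-oxo-2-[(trimethylsilyl)oxy]butyl}furan-3-carbaldehyde | O=Cc1c(CO[Si](C)(C)C(C)(C)C)coc1C[C@](C)(O[Si](C)(C)C)C(C)=O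
F6 | step 8 | ethyl (4S)-4-[4-{[(tert-butyldimethylsilyl)oxy]methyl}-2-{(2S)-2-methyl-3-oxo-2-[(trimethylsilyl)oxy]butyl}furan-3-yl]-4-hydroxy-2-methylidenebutanoate | CCOC(=O)C(=C)C[C@H](O)c1c(CO[Si](C)(C)C(C)(C)C)coc1C[C@](C)(O[Si](C)(C)C)C(C)=O
F7 | step 8 | (5S)-5-[4-{[(tert-butyldimethylsilyl)oxy]methyl}-2-{(2S)-2-methyl-3-oxo-2-[(trimethylsilyl)oxy]butyl}furan-3-yl]-3-methylideneoxolan-2-one | C=C1C[C@H](OC1=O)c1c(CO[Si](C)(C)C(C)(C)C)coc1C[C@](C)(O[Si](C)(C)C)C(C)=O
F8 | step 3 | 2,2-dimethyl-6-methylidene-4-[(trimethylsilyl)oxy]-6H-1,3-dioxine | C=C1C=C(O[Si](C)(C)C)OC(C)(C)O1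
F9 | step 3 | 2,2-dimethyl-6-{(2S)-2-methyl-3-oxo-2-[(trimethylsilyl)oxy]butyl}-4H-1,3-dioxin-4-one | CC(=O)[C@@](C)(O[Si](C)(C)C)CC1=CC(=O)OC(C)(C)O1
F10 | step 3 | (5S)-5-methyl-5-[(trimethylsilyl)oxy]hept-1-ene-1,3,6-trione (acylketene) | O=C=CC(=O)C[C@](C)(O[Si](C)(C)C)C(C)=O
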